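All runs were generated by integration for substances that don't exist; scatter was added.

In a one-step world target would climb at a single slope from the first minute, but Thursday's run does not.

common to all: free catalyst 0.66 mol%

| run | solid substrate | second substrate | protic impurity | remark | time |
|---|---|---|---|---|---|
| Thursday's | 10 mM | 2 equiv | 2 mM | run made earlier |  |
| flask | 20 mM | 2.00 equiv | 2.00 mM |  | 80 min |

Thursday's run (percent of the solid substrate charged)

| time / min | target / % | idle complex / % |
|---|---|---|
| 1.50 | 0.1 | 1.0 |
| 5.00 | 0.4 | 0.6 |
| 8.00 | 0.8 | 0 |
| 12.0 | 1.9 | 0 |
| 20.0 | 3.2 | 0.5 |
| 25.0 | 5.2 | 0.1 |

(each reading ± 0.3 percentage points)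

- target is meant together with its idle complex
- solid, in amounts per volume of the solution: solid substrate
- at the start none of the solid substrate is in solution
- no earlier run changes the charge of free catalyst; that part of a forecast is a guess

- target and idle complex together at 80 min, in percent of the solid substrate charged
- the change that raises the amount of target and idle complex together at 80 min, in percent of the solid substrate charged most ("none" if none brings more than 2 percentage points) (dusk / noon / summer / none)
- amount of target and idle complex together at 80 min, in percent of the solid substrate charged, after noon

- dusk: doubling the amount of free catalyst, all else as stated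
- noon: doubling the solubility of the solid substrate, all else as stated
- summer: doubling the dissolution coefficient of the solid substrate, all else as stated

By 8.00 min Thursday's run shows 0.8%, while from 12.0 min to 25.0 min target rises faster than before. We carry the late end of that run as a turnover frequency, target made per catalyst charged per minute: 0.385 min⁻¹, a reading with scatter 0.3 percentage points at each end. On our ladder one turnover, as read from Thursday's run, takes 2.60 min, the lag in that run lasts about 12.0 min, longer than a turnover, and the asked 80 min is longer than that lag. So we treat the flask as mostly straight stretch.

The flask is charged with 0.132 mM of free catalyst against 0.0660 mM on Thursday, but the loading is the same, so in percent we keep the slope, 0.00254 min⁻¹ as a fraction of the charge. At the far end, if each protic impurity spoils one solid substrate, it costs the flask 10.0%, and the remaining charge stands above our line. Joining the ends from Thursday's last reading, we reckon 19.2%. Our slope is the loading times the turnover frequency, so we guess dusk, with noon a little above the line; the guess is ours, as no earlier run changes the charge of free catalyst.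

The forecast gives 27%, noon as best and 50% after noon, holding that “Doubling solubility doubles dissolved substrate”; its first number stands above our line and its choice differs from ours.

The flask gives 16.9%. The best change is dusk, gaining 8.2 points against 3.3 points for noon and 2.7 points for summer, and noon reaches 20.2%.

    solid substrate ⇌ starting material, rate k1*(cs1 - [starting material]) while solid is left; crystals form when [starting material] > cs1 (solubility = 18.0 mM, k = 0.0300 min⁻¹)
    free catalyst + target ⇌ idle complex, settled at all times (K = 1600 L mol⁻¹)
    catalyst intermediate A → free catalyst + target (k = 5.40 min⁻¹)
    catalyst intermediate B → free catalyst + second product (k = 4.30 min⁻¹)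
    second substrate + free catalyst ⇌ catalyst intermediate B (K = 11.0 L mol⁻¹, k = 240 L mol⁻¹ min⁻¹)
    starting material + protic impurity → quenched substrate (k = 170 L mol⁻¹ min⁻¹)
    starting material + free catalyst ⇌ catalyst intermediate A (K = 52.0 L mol⁻¹, k = 280 L mol⁻¹ min⁻¹)

From 40.0 min to 80 min this flask turned over at 0.335 min⁻¹, and over its whole run at 0.320 min⁻¹ on average. The neighbour with 50 mM of solid substrate has the same loading, so the same turnover frequency, 0.385 min⁻¹, gives the same 19.2%. That neighbour gives 11.0%, an average of 0.207 min⁻¹, slower than the flask. At its end the neighbour holds 79.9% of its catalyst as idle complex and 9.58% as free catalyst.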